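**Retrosynthetic overview**

1. The target is read as fisetinidol-(4α→8)-6-methylcatechin: upper unit (2R,3S,4S), 2,3-trans-3,4-trans; lower unit (2R,3S). The last step is hydrogenolysis of nine benzyl ethers.
2. Feature: C4 of the upper unit is a doubly benzylic methine between C4a of the upper ring A and C8 of the lower ring A. C8 is flanked by the oxygen-bearing C7 and C8a and lies para to the oxygen-bearing C5, so a C4 cation is a quinone-methide-type ion stabilised by three oxygens and can be formed from either carbinol epimer.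
3. Key disconnection C4–C4a: ring C of the upper unit, the only ring built in the route, closes by intramolecular Friedel–Crafts alkylation of a 3-benzyloxyphenyl ether. Before it, C4–C8 comes from an 8-lithio-6-methylcatechin ether and an α-benzyloxy-β-aryloxy aldehyde.
4. The aldehyde carries C2, C3 and the C2–O1 ether of the upper unit, made by Sharpless epoxidation of 3,4-dibenzyloxycinnamyl alcohol and invertive benzylic opening with 3-benzyloxyphenol.
5. The lower unit keeps rings A, B and C of (+)-catechin intact: perbenzylation, C8 bromination, C6 iodination, then iodine-selective exchange and methylation.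

Key step: step 15

Remark: phenoxide and alkoxide salts formed by simple deprotonation, and metal alkoxides present before aqueous work-up, are treated as forms of the numbered compound and are not numbered separately.

**Route**

Step 1
Reactants: 1 3,4-bis(benzyloxy)benzaldehyde
Product: 2 ethyl (E)-3-[3,4-bis(benzyloxy)phenyl]acrylate
Conditions: Ph3P=CHCO2Et (1.2 equiv), toluene, 90 °C
Reagents that add atoms: ethyl (triphenylphosphoranylidene)acetate, CCOC(=O)C=P(c1ccccc1)(c1ccccc1)c1ccccc1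
Why: Wittig olefination with a stabilised ylide, which should give the (E)-cinnamate from an aromatic aldehyde.

Step 2
Reactants: 2 ethyl (E)-3-[3,4-bis(benzyloxy)phenyl]acrylate
Product: 3 (E)-3-[3,4-bis(benzyloxy)phenyl]prop-2-en-1-ol
Conditions: i-Bu2AlH (2.5 equiv), CH2Cl2, −78 → 0 °C; aq. potassium sodium tartrate
Reagents that add atoms: none
Why: 1,2-reduction of a conjugated ester by i-Bu2AlH should give the allylic alcohol without touching the alkene or the benzyl ethers.

Step 3
Reactants: 3 (E)-3-[3,4-bis(benzyloxy)phenyl]prop-2-en-1-ol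
Product: 4 (2S,3S)-3-[3,4-bis(benzyloxy)phenyl]oxiran-2-ylmethanol
Conditions: Ti(Oi-Pr)4 (10 mol %), L-(+)-diisopropyl tartrate (12 mol %), t-BuOOH (2 equiv, anhydrous), 4 Å MS, CH2Cl2, −20 °C; aq. NaOH/brine, 0 °C; crude 4 used at once
Reagents that add atoms: tert-butyl hydroperoxide, CC(C)(C)OO
Why: Sharpless asymmetric epoxidation, in which the L-(+)-tartrate ligand directs oxygen to the alkene face that gives the (2S,3S)-trans-epoxide from an (E)-3-arylallyl alcohol, so both new stereocentres are set by the ligand.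

Step 4
Reactants: 4 (2S,3S)-3-[3,4-bis(benzyloxy)phenyl]oxiran-2-ylmethanol; 5 3-(benzyloxy)phenol
Product: 6 (2S,3R)-3-[3-(benzyloxy)phenoxy]-3-[3,4-bis(benzyloxy)phenyl]propane-1,2-diol
Conditions: 5 (1.5 equiv), NaOH (1.5 equiv), dioxane/H2O, 60 °C
Reagents that add atoms: none
Why: SN2 opening of the epoxide by phenoxide at the benzylic C3, the known regiochemistry for 3-arylglycidols with aryloxides under base, inverts C3 (S to R), leaves C2 untouched and gives the anti relationship required for a 2,3-trans flavan.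

Step 5
Reactants: 6 (2S,3R)-3-[3-(benzyloxy)phenoxy]-3-[3,4-bis(benzyloxy)phenyl]propane-1,2-diol
Product: 7 (2S,3R)-3-[3-(benzyloxy)phenoxy]-3-[3,4-bis(benzyloxy)phenyl]-1-(tert-butyldiphenylsilyloxy)propan-2-ol
Conditions: TBDPSCl (1.1 equiv), imidazole, CH2Cl2, 0 °C
Reagents that add atoms: tert-butyl(chloro)diphenylsilane, CC(C)(C)[Si](Cl)(c1ccccc1)c1ccccc1
Why: Silylation with a bulky chlorosilane should take only the primary hydroxyl of the 1,2-diol.

Step 6
Reactants: 7 (2S,3R)-3-[3-(benzyloxy)phenoxy]-3-[3,4-bis(benzyloxy)phenyl]-1-(tert-butyldiphenylsilyloxy)propan-2-ol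
Product: 8 (2S,3R)-2-(benzyloxy)-3-[3-(benzyloxy)phenoxy]-3-[3,4-bis(benzyloxy)phenyl]-1-(tert-butyldiphenylsilyloxy)propane
Conditions: BnBr, Bu4NI (cat.), then NaH, THF/DMF, 0 °C → rt
Reagents that add atoms: benzyl bromide, BrCc1ccccc1
Why: Williamson etherification of the secondary alkoxide, generated in the presence of benzyl bromide so that it is trapped before the silyl group can migrate.

Step 7
Reactants: 8 (2S,3R)-2-(benzyloxy)-3-[3-(benzyloxy)phenoxy]-3-[3,4-bis(benzyloxy)phenyl]-1-(tert-butyldiphenylsilyloxy)propane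
Product: 9 (2S,3R)-2-(benzyloxy)-3-[3-(benzyloxy)phenoxy]-3-[3,4-bis(benzyloxy)phenyl]propan-1-ol
Conditions: Bu4NF, THF, 0 °C → rt
Reagents that add atoms: none
Why: Fluoride-mediated desilylation frees the primary alcohol and leaves the benzyl and aryl ethers alone.

Step 8
Reactants: 9 (2S,3R)-2-(benzyloxy)-3-[3-(benzyloxy)phenoxy]-3-[3,4-bis(benzyloxy)phenyl]propan-1-ol
Product: 10 (2R,3R)-2-(benzyloxy)-3-[3-(benzyloxy)phenoxy]-3-[3,4-bis(benzyloxy)phenyl]propanal
Conditions: Dess–Martin periodinane, NaHCO3, CH2Cl2, 0 °C → rt; used crude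
Reagents that add atoms: none
Why: Dess–Martin oxidation under buffered, amine-free conditions should give the α-alkoxy aldehyde without epimerisation at C2 or β-elimination of the aryloxide (the descriptor at C2 changes only because the CIP priorities change).

Step 9
Reactants: 11 (+)-catechin
Product: 12 (2R,3S)-5,7-bis(benzyloxy)-2-[3,4-bis(benzyloxy)phenyl]chroman-3-ol
Conditions: BnBr (4.4 equiv), K2CO3, DMF, 0 °C → rt
Reagents that add atoms: benzyl bromide, BrCc1ccccc1
Why: Williamson etherification in which K2CO3 deprotonates only the four phenols, so the aliphatic 3-OH stays free and the mild, cold conditions avoid base-induced C2 epimerisation.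

Step 10
Reactants: 12 (2R,3S)-5,7-bis(benzyloxy)-2-[3,4-bis(benzyloxy)phenyl]chroman-3-ol
Product: 13 (2R,3S)-3,5,7-tris(benzyloxy)-2-[3,4-bis(benzyloxy)phenyl]chromane
Conditions: NaH, BnBr, DMF, 0 °C → rt
Reagents that add atoms: benzyl bromide, BrCc1ccccc1
Why: Williamson etherification of the secondary alkoxide; with all phenols capped no quinone-methide epimerisation pathway is open.

Step 11
Reactants: 13 (2R,3S)-3,5,7-tris(benzyloxy)-2-[3,4-bis(benzyloxy)phenyl]chromane
Product: 14 (2R,3S)-3,5,7-tris(benzyloxy)-2-[3,4-bis(benzyloxy)phenyl]-8-bromochromane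
Conditions: NBS (1.0 equiv), CH2Cl2, −78 → 0 °C
Reagents that add atoms: N-bromosuccinimide, O=C1CCC(=O)N1Br
Why: Electrophilic aromatic bromination; with one equivalent of NBS the C8 position (ortho to O1 and O7, para to O5) of 5,7-di-O-benzyl flavan-3-ol ethers reacts ahead of C6, which sits between two benzyloxy groups.

Step 12
Reactants: 14 (2R,3S)-3,5,7-tris(benzyloxy)-2-[3,4-bis(benzyloxy)phenyl]-8-bromochromane
Product: 15 (2R,3S)-3,5,7-tris(benzyloxy)-2-[3,4-bis(benzyloxy)phenyl]-8-bromo-6-iodochromane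
Conditions: NIS (1.2 equiv), CF3CO2H (cat.), CH2Cl2/MeCN, 0 °C → rt, dark
Reagents that add atoms: N-iodosuccinimide, O=C1CCC(=O)N1I
Why: Electrophilic aromatic iodination at C6, the only remaining ring A CH, which is ortho to two benzyloxy groups and para to O1 and so far more nucleophilic than ring B.

Step 13
Reactants: 15 (2R,3S)-3,5,7-tris(benzyloxy)-2-[3,4-bis(benzyloxy)phenyl]-8-bromo-6-iodochromane
Product: 17 (2R,3S)-3,5,7-tris(benzyloxy)-2-[3,4-bis(benzyloxy)phenyl]-8-bromo-6-methylchromane, via C6 aryllithium 16 (not isolated)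
Conditions: n-BuLi (1.05 equiv), THF, −78 °C, 10 min; MeI (5 equiv), −78 → 0 °C
Reagents that add atoms: iodomethane, CI
Why: Halogen–lithium exchange followed by SN2 methylation; at −78 °C iodine exchanges far faster than bromine, so only C6 is lithiated and the C8 bromide is kept for step 14.

Step 14
Reactants: 17 (2R,3S)-3,5,7-tris(benzyloxy)-2-[3,4-bis(benzyloxy)phenyl]-8-bromo-6-methylchromane; 10 (2R,3R)-2-(benzyloxy)-3-[3-(benzyloxy)phenoxy]-3-[3,4-bis(benzyloxy)phenyl]propanal
Product: 19 (2S,3R)-2-(benzyloxy)-3-[3-(benzyloxy)phenoxy]-3-[3,4-bis(benzyloxy)phenyl]-1-[(2R,3S)-penta-O-benzyl-6-methylcatechin-8-yl]propan-1-ol (both C1 epimers), via C8 aryllithium 18 (not isolated)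
Conditions: 17 (1.2 equiv), n-BuLi (1.15 equiv), THF, −78 °C; then 10 (1.0 equiv) in THF, −78 °C; H2O
Reagents that add atoms: none
Why: Bromine–lithium exchange and 1,2-addition of the aryllithium to the aldehyde at −78 °C, a known way to attach carbon electrophiles to C8 of perbenzylated flavan-3-ols; the new carbinol centre forms as a mixture, which is immaterial because step 15 passes through a planar cation.

Step 15
Reactants: 19 precursor carbinol (both C1 epimers)
Product: 21 nona-O-benzyl fisetinidol-(4α→8)-6-methylcatechin, via C4 benzylic cation 20 (not isolated)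
Conditions: BF3·OEt2 (0.5 equiv), 4 Å MS, CH2Cl2 (5 mM), −78 → −30 °C; Et3N
Reagents that add atoms: none
Why: BF3 activates the C4 hydroxyl of either epimer of 19 and loss of water gives the single cation 20, whose charge is shared with O7, O1 and O5 of the lower ring A; the tethered 3-benzyloxyphenyl ether attacks it through the carbon ortho to the ether oxygen and para to the benzyloxy group, and loss of a proton restores the arene (intramolecular Friedel–Crafts alkylation). The closest known reactions are acid-mediated cyclisations of 1-aryl-3-aryloxypropan-1-ols to 4-arylchromans and the capture of C4 cations of perbenzylated flavan-3-ols by electron-rich arenes. Ring C of the upper unit closes in the 6-exo-trig mode with respect to the cationic carbon (the stabilising lower ring lies outside the new ring) through a chair-like transition state. The new C4 stereocentre is controlled by the existing C2 and C3 centres: with the C2 aryl and C3 benzyloxy groups equatorial, the cation should react through the C3–C4 rotamer that places the bulky lower flavan unit pseudo-equatorial, which gives the 3,4-trans, 2,4-cis (4S) product. The step needs attack para rather than ortho to the benzyloxy group (the ortho site lies between two oxygens and is crowded) and six-membered closure onto the ether ring rather than five-membered closure onto the less activated ring B; the substrate favours both, and low temperature, high dilution and a sub-stoichiometric mild Lewis acid should keep the nine benzyl ethers and the benzylic C2–O1 bond intact.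

Step 16
Reactants: 21 nona-O-benzyl fisetinidol-(4α→8)-6-methylcatechin
Product: 22 fisetinidol-(4α→8)-6-methylcatechin (CNP0288113.1)
Conditions: H2 (1 atm), Pd(OH)2/C, THF/MeOH, rt
Reagents that add atoms: none
Why: Catalytic hydrogenolysis of the benzyl ethers; under neutral conditions at room temperature the cyclic benzylic C2–O1 bonds and the C4–C8 bond of a 4-arylflavan should survive and no stereocentre is touched.

**Compound list**

1 | 3,4-bis(benzyloxy)benzaldehyde | O=Cc1ccc(OCc2ccccc2)c(OCc2ccccc2)c1 | starting material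
2 | ethyl (E)-3-[3,4-bis(benzyloxy)phenyl]acrylate | CCOC(=O)/C=C/c1ccc(OCc2ccccc2)c(OCc2ccccc2)c1 | intermediate
3 | (E)-3-[3,4-bis(benzyloxy)phenyl]prop-2-en-1-ol | OC/C=C/c1ccc(OCc2ccccc2)c(OCc2ccccc2)c1 | intermediate
4 | (2S,3S)-3-[3,4-bis(benzyloxy)phenyl]oxiran-2-ylmethanol | OC[C@@H]1O[C@H]1c1ccc(OCc2ccccc2)c(OCc2ccccc2)c1 | intermediate
5 | 3-(benzyloxy)phenol | Oc1cccc(OCc2ccccc2)c1 | starting material
6 | (2S,3R)-3-[3-(benzyloxy)phenoxy]-3-[3,4-bis(benzyloxy)phenyl]propane-1,2-diol | OC[C@H](O)[C@@H](c1ccc(OCc2ccccc2)c(OCc2ccccc2)c1)Oc1cccc(OCc2ccccc2)c1 | intermediate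
7 | (2S,3R)-3-[3-(benzyloxy)phenoxy]-3-[3,4-bis(benzyloxy)phenyl]-1-(tert-butyldiphenylsilyloxy)propan-2-ol | CC(C)(C)[Si](c1ccccc1)(c1ccccc1)OC[C@H](O)[C@@H](c1ccc(OCc2ccccc2)c(OCc2ccccc2)c1)Oc1cccc(OCc2ccccc2)c1 | intermediate
8 | (2S,3R)-2-(benzyloxy)-3-[3-(benzyloxy)phenoxy]-3-[3,4-bis(benzyloxy)phenyl]-1-(tert-butyldiphenylsilyloxy)propane | CC(C)(C)[Si](c1ccccc1)(c1ccccc1)OC[C@H](OCc1ccccc1)[C@@H](c1ccc(OCc2ccccc2)c(OCc2ccccc2)c1)Oc1cccc(OCc2ccccc2)c1 | intermediate
9 | (2S,3R)-2-(benzyloxy)-3-[3-(benzyloxy)phenoxy]-3-[3,4-bis(benzyloxy)phenyl]propan-1-ol | OC[C@H](OCc1ccccc1)[C@@H](c1ccc(OCc2ccccc2)c(OCc2ccccc2)c1)Oc1cccc(OCc2ccccc2)c1 | intermediate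
10 | (2R,3R)-2-(benzyloxy)-3-[3-(benzyloxy)phenoxy]-3-[3,4-bis(benzyloxy)phenyl]propanal | O=C[C@H](OCc1ccccc1)[C@@H](c1ccc(OCc2ccccc2)c(OCc2ccccc2)c1)Oc1cccc(OCc2ccccc2)c1 | intermediate
11 | (+)-catechin, (2R,3S) | Oc1cc(O)c2c(c1)O[C@H](c1ccc(O)c(O)c1)[C@@H](O)C2 | starting material
12 | (2R,3S)-5,7-bis(benzyloxy)-2-[3,4-bis(benzyloxy)phenyl]chroman-3-ol | c1c(OCc3ccccc3)c2c(cc1OCc1ccccc1)O[C@H](c1ccc(OCc3ccccc3)c(OCc3ccccc3)c1)[C@@H](O)C2 | intermediate
13 | (2R,3S)-3,5,7-tris(benzyloxy)-2-[3,4-bis(benzyloxy)phenyl]chromane (penta-O-benzylcatechin) | c1c(OCc3ccccc3)c2c(cc1OCc1ccccc1)O[C@H](c1ccc(OCc3ccccc3)c(OCc3ccccc3)c1)[C@@H](OCc1ccccc1)C2 | intermediate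
14 | (2R,3S)-3,5,7-tris(benzyloxy)-2-[3,4-bis(benzyloxy)phenyl]-8-bromochromane | c1c(OCc3ccccc3)c2c(c(Br)c1OCc1ccccc1)O[C@H](c1ccc(OCc3ccccc3)c(OCc3ccccc3)c1)[C@@H](OCc1ccccc1)C2 | intermediate
15 | (2R,3S)-3,5,7-tris(benzyloxy)-2-[3,4-bis(benzyloxy)phenyl]-8-bromo-6-iodochromane | Ic1c(OCc3ccccc3)c2c(c(Br)c1OCc1ccccc1)O[C@H](c1ccc(OCc3ccccc3)c(OCc3ccccc3)c1)[C@@H](OCc1ccccc1)C2 | intermediate
16 | C6 aryllithium: (2R,3S)-penta-O-benzyl-8-bromocatechin-6-yllithium | [Li]c1c(OCc3ccccc3)c2c(c(Br)c1OCc1ccccc1)O[C@H](c1ccc(OCc3ccccc3)c(OCc3ccccc3)c1)[C@@H](OCc1ccccc1)C2 | intermediate (not isolated)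
17 | (2R,3S)-3,5,7-tris(benzyloxy)-2-[3,4-bis(benzyloxy)phenyl]-8-bromo-6-methylchromane | Cc1c(OCc3ccccc3)c2c(c(Br)c1OCc1ccccc1)O[C@H](c1ccc(OCc3ccccc3)c(OCc3ccccc3)c1)[C@@H](OCc1ccccc1)C2 | intermediate
18 | C8 aryllithium: (2R,3S)-penta-O-benzyl-6-methylcatechin-8-yllithium | Cc1c(OCc3ccccc3)c2c(c([Li])c1OCc1ccccc1)O[C@H](c1ccc(OCc3ccccc3)c(OCc3ccccc3)c1)[C@@H](OCc1ccccc1)C2 | intermediate (not isolated)
19 | (2S,3R)-2-(benzyloxy)-3-[3-(benzyloxy)phenoxy]-3-[3,4-bis(benzyloxy)phenyl]-1-[(2R,3S)-penta-O-benzyl-6-methylcatechin-8-yl]propan-1-ol, both C1 epimers | OC(c1c(OCc3ccccc3)c(C)c(OCc3ccccc3)c2c1O[C@H](c1ccc(OCc3ccccc3)c(OCc3ccccc3)c1)[C@@H](OCc1ccccc1)C2)[C@H](OCc1ccccc1)[C@@H](c1ccc(OCc2ccccc2)c(OCc2ccccc2)c1)Oc1cccc(OCc2ccccc2)c1 | intermediate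
20 | C4 benzylic cation derived from 19 | [CH+](c1c(OCc3ccccc3)c(C)c(OCc3ccccc3)c2c1O[C@H](c1ccc(OCc3ccccc3)c(OCc3ccccc3)c1)[C@@H](OCc1ccccc1)C2)[C@H](OCc1ccccc1)[C@@H](c1ccc(OCc2ccccc2)c(OCc2ccccc2)c1)Oc1cccc(OCc2ccccc2)c1 | intermediate (not isolated)
21 | nona-O-benzyl fisetinidol-(4α→8)-6-methylcatechin, upper unit (2R,3S,4S), lower unit (2R,3S) | Cc1c(OCc5ccccc5)c2c(c([C@@H]3c4ccc(OCc5ccccc5)cc4O[C@H](c4ccc(OCc5ccccc5)c(OCc5ccccc5)c4)[C@H]3OCc3ccccc3)c1OCc1ccccc1)O[C@H](c1ccc(OCc3ccccc3)c(OCc3ccccc3)c1)[C@@H](OCc1ccccc1)C2 | intermediate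
22 | (2R,3S,4S)-2-(3,4-dihydroxyphenyl)-4-[(2R,3S)-2-(3,4-dihydroxyphenyl)-3,5,7-trihydroxy-6-methylchroman-8-yl]chroman-3,7-diol | Cc1c(O)c2c(c([C@@H]3c4ccc(O)cc4O[C@H](c4ccc(O)c(O)c4)[C@H]3O)c1O)O[C@H](c1ccc(O)c(O)c1)[C@@H](O)C2 | target

**Step count**

Total: 16 steps. Longest linear sequence: 11 steps (steps 1–8, 14, 15, 16). The catechin branch (steps 9–13) joins at step 14.

**Steps most likely to fail**

Step 15. The cation may be consumed by other pathways: five-membered closure onto ring B, a 1,2-hydride shift from C3, or closure through the rotamer that gives the 3,4-cis epimer. The fallback closes ring C of the upper unit first and makes the C4–C8 bond intermolecularly. It sets out from aldehyde 10 and bromide 17 and returns at 21. Aldehyde 10 would be oxidised (NaClO2, NaH2PO4, 2-methyl-2-butene, t-BuOH/H2O) to the (2R,3R)-propanoic acid F1. Treatment with (CF3CO)2O in CH2Cl2 should acylate the resorcinol ether ring para to its benzyloxy group (intramolecular Friedel–Crafts acylation) and give tetra-O-benzylfustin F2, whose 2,3-trans arrangement is also the thermodynamic one. NaBH4 would then give the flavan-4-ol F3. Bromide 17 would be converted into the C8–H compound penta-O-benzyl-6-methylcatechin F4 (n-BuLi, THF, −78 °C, then MeOH). F3 and an excess of F4 with BF3·OEt2 or Me3SiOTf in CH2Cl2 at −78 °C should give 21; this is the established coupling of a perbenzylated flavan C4 cation with C8 of a perbenzylated flavan-3-ol, in which the nucleophile enters anti to the 3-benzyloxy group.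

Step 14. The hindered, basic aryllithium 18 may deprotonate the aldehyde at C2 instead of adding, which would lead to epimerisation and β-elimination of 3-benzyloxyphenoxide. The fallback is acylation followed by reduction. It sets out from aldehyde 10 and bromide 17 and returns at 19. The acid F1, made from 10 as above, would be coupled with MeNHOMe·HCl (EDC·HCl, HOBt, i-Pr2NEt, CH2Cl2) to the Weinreb amide F5. Aryllithium 18 (from 17, n-BuLi, THF, −78 °C) should add once, through the stable chelated adduct, to give the aryl ketone F6. Reduction with NaBH4/CeCl3·7H2O in MeOH/THF at −20 °C should give 19 as an epimer mixture, which is all step 15 needs.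

Step 3. The electron-rich benzylic epoxide may be opened by isopropanol, tert-butanol or the tartrate under the Lewis-acidic titanium conditions, or during work-up, before it can be used. The fallback epoxidises under buffered basic conditions without a Lewis acid, with the hydroxyl already protected. It sets out from 3 and returns at 7. Alcohol 3 would be silylated (TBDPSCl, imidazole) to the silyl ether F7. Shi epoxidation with the L-fructose-derived ketone (the enantiomer of the usual D-fructose-derived catalyst), Oxone (2KHSO5·KHSO4·K2SO4) and K2CO3 in MeCN/(MeO)2CH2/H2O at 0 °C should give the (2S,3S)-epoxide F8. Opening with 5 and Cs2CO3 in DMF at 60 °C, at the benzylic carbon with inversion, would give 7.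

**Further compounds**

F1 | step 15 | (2R,3R)-2-(benzyloxy)-3-[3-(benzyloxy)phenoxy]-3-[3,4-bis(benzyloxy)phenyl]propanoic acid | OC(=O)[C@H](OCc1ccccc1)[C@@H](c1ccc(OCc2ccccc2)c(OCc2ccccc2)c1)Oc1cccc(OCc2ccccc2)c1
F2 | step 15 | (2R,3R)-3,7-bis(benzyloxy)-2-[3,4-bis(benzyloxy)phenyl]chroman-4-one (tetra-O-benzylfustin) | O=C1c2ccc(OCc3ccccc3)cc2O[C@H](c2ccc(OCc3ccccc3)c(OCc3ccccc3)c2)[C@H]1OCc1ccccc1
F3 | step 15 | (2R,3S)-3,7-bis(benzyloxy)-2-[3,4-bis(benzyloxy)phenyl]chroman-4-ol (C4 epimers) | OC1c2ccc(OCc3ccccc3)cc2O[C@H](c2ccc(OCc3ccccc3)c(OCc3ccccc3)c2)[C@H]1OCc1ccccc1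
F4 | step 15 | (2R,3S)-3,5,7-tris(benzyloxy)-2-[3,4-bis(benzyloxy)phenyl]-6-methylchromane | Cc1c(OCc3ccccc3)c2c(cc1OCc1ccccc1)O[C@H](c1ccc(OCc3ccccc3)c(OCc3ccccc3)c1)[C@@H](OCc1ccccc1)C2
F5 | step 14 | (2R,3R)-2-(benzyloxy)-3-[3-(benzyloxy)phenoxy]-3-[3,4-bis(benzyloxy)phenyl]-N-methoxy-N-methylpropanamide | CON(C)C(=O)[C@H](OCc1ccccc1)[C@@H](c1ccc(OCc2ccccc2)c(OCc2ccccc2)c1)Oc1cccc(OCc2ccccc2)c1
F6 | step 14 | (2R,3R)-2-(benzyloxy)-3-[3-(benzyloxy)phenoxy]-3-[3,4-bis(benzyloxy)phenyl]-1-[(2R,3S)-penta-O-benzyl-6-methylcatechin-8-yl]propan-1-one | O=C(c1c(OCc3ccccc3)c(C)c(OCc3ccccc3)c2c1O[C@H](c1ccc(OCc3ccccc3)c(OCc3ccccc3)c1)[C@@H](OCc1ccccc1)C2)[C@H](OCc1ccccc1)[C@@H](c1ccc(OCc2ccccc2)c(OCc2ccccc2)c1)Oc1cccc(OCc2ccccc2)c1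
F7 | step 3 | (E)-3-[3,4-bis(benzyloxy)phenyl]prop-2-en-1-yl tert-butyldiphenylsilyl ether | CC(C)(C)[Si](c1ccccc1)(c1ccccc1)OC/C=C/c1ccc(OCc2ccccc2)c(OCc2ccccc2)c1
F8 | step 3 | tert-butyl{[(2S,3S)-3-(3,4-bis(benzyloxy)phenyl)oxiran-2-yl]methoxy}diphenylsilane | CC(C)(C)[Si](c1ccccc1)(c1ccccc1)OC[C@@H]1O[C@H]1c1ccc(OCc2ccccc2)c(OCc2ccccc2)c1
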